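## The problem

The target 21 has a fully substituted six-membered ring A (numbered here C1(=O), C2, C3(–O3), C4, C5(=O), C6) whose C2=C3 enol ether is fused to a dihydrofuran (ring B: O3–C2'–C1', with C1' on C2), and C2' carries the carbinol carbon C3' with a methyl and a 4-methylpent-3-enyl group. The four stereocentres form two separate domains: the quaternary carbons C4 (CH3, prenyl) and C6 (prenyl, isobutyryl), 1,3 across the C5 ketone, and the vicinal pair C2'/C3'. Neither domain can steer the other and C4 and C6 cannot be epimerised, so their relative configuration (the prenyl CH2 on C4 cis to the acyl carbon on C6) must be correct when the bonds are made, while C2'/C3' are best taken from a reagent-controlled epoxidation. Ring B must close through O3 and not through O1. C6 bears three acyl groups (C1, C5, isobutyryl) and is cleaved by nucleophilic base (retro-Claisen); the enol next to prenyl groups and the tertiary alcohol do not tolerate acid; three Me2C=CH groups forbid late oxidation. The enabling feature is that C1–C2–C3 is a malonyl unit and C4–C5–C6 a ketone with both α-carbons, and that C4 with its methyl, C5, C6, the isobutyryl C=O with its isopropyl group and the first two carbons of the C4 prenyl group are the ten carbons of carvacrol, with C5 as the phenol carbon. Ring A can therefore be closed as the second ring of a bicyclo[3.3.1]nonane on a carvacrol-derived cyclohexene, and the bridge cut later at its alkene.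

## Retrosynthesis

**Ring B and side chain.** Cutting O3–C2' and C2–C1' leads from 21 to the enolised trione 16 and the epoxy iodide 19. The neighbouring option, a late epoxidation of a C2-neryl group, would have to pick one of four trisubstituted alkenes. 16 keeps only the C4/C6 domain and 19 only the C2'/C3' domain. The forward step must alkylate carbon C2 and not oxygen, then open the epoxide 5-exo at C2' through O3 with inversion, with a base that does not attack the acyl groups on C6.

**Side-chain fragment.** 19 comes from the epoxy alcohol 18 by C–O to C–I exchange, and 18 from nerol 17 by cutting the two epoxide C–O bonds. The Z-alkene of 17 maps onto the relative configuration of C2'/C3'; an E-alkene would give the wrong diastereomer. The forward reaction is a Sharpless epoxidation with the D-(−)-tartrate.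

**Unbridging in reverse.** 16 is the demethylated form of the vinylogous ester 15. Cutting both Me2C=CH double bonds of 15 gives the keto-dialdehyde 14. Joining the aldehyde carbon of the C4 arm to the isobutyryl carbonyl carbon as a ring C=C, and extending the other aldehyde to an allyl terminus, gives the bicyclic enol ether 13. Separate quaternisations of C4 and C6 on a monocyclic trione would give no control of their relation and would require acylation at a hindered carbon. Tying the two cis groups into one ring makes the relation a geometric necessity and removes the triacyl carbon from all earlier intermediates. The forward steps must cleave a hindered trisubstituted alkene and a terminal one without touching the vinylogous ester, and olefinate both aldehydes before they undergo aldol reactions.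

**Absolute configuration.** 13 is the methyl ether of the (1S,5R)-trione 12, freed from its salt 11 with the amine 10, which is crystallised from racemic 9. Compound 9 is the first acidic, rigid compound of the route, so every later step carries one enantiomer. Separating diastereomers after coupling with 19 would waste both advanced fragments. The forward step needs one diastereomeric salt to crystallise cleanly.

**Key disconnection.** Cutting C3–C4 and C1–C6 of 9 gives malonyl dichloride 7 (C1–C2–C3) and the silyl dienol ether 6. A one-bond-at-a-time assembly (acylation, then Claisen condensation) costs more steps. In the [3+3] mode the tether on C4 can reach C6 only on its own face, so the second centre needs no separate control. A bicycle with two quaternary stereocentres is reduced to a monocyclic diene whose only stereocentre is erased in the step. The forward reaction must acylate the methyl-bearing enol carbon first and then the allyl-bearing carbon at its α-position, not the ring CH in the γ-position.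

**The diene.** 6 comes from the aryl silyl ether 5 by Birch reduction, 5 from 6-allylcarvacrol 4 by silylation, 4 from the allyl ether 3 by Claisen rearrangement, and 3 from carvacrol 1 and allyl bromide 2. A silyl group is chosen over methyl because it leaves after the first acylation, so the second acylation runs through a metal enolate.

## Roads not taken

**Alternative 1:** The cut is C2–C1' and C3–O3. Under base, C2 of the C6-enolic trione A1 would open the terminal epoxide A2, formed in situ from 18 by Payne rearrangement, and the freed C2' alkoxide would condense on C3 to give the ring A/B enol A3. The road is shorter, needs no alkene cleavage, and places the C2' oxygen with net inversion from a cheap epoxy alcohol; in step count it is better than the chosen plan. Its weak points are structural. The C2' alkoxide can condense on C3 or on C1. Dehydrative closure under base is not a given, and acid is excluded by the tertiary alcohol and the prenyl group. C6 is still enolic in A3, so the quaternary centre with prenyl and isobutyryl must be made last by C-prenylation of an acyl-bearing enol carbon, with O-alkylation as competitor and only 1,3-induction from C4 across a carbonyl group. A1 also needs its C4 centre in absolute sense. The chosen plan is longer, but the C4/C6 relation is fixed by a ring and no dearomative quaternisation at an acyl-bearing carbon is needed.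

**Alternative 2:** The cut is C5–C6 and C1–C2, with C4–C5 broken and re-formed. Heating the cyclobutenone A4 with the siloxyalkyne A5 would give, by ring opening to a vinylketene, [2+2] addition, a second ring opening and 6π closure, the cyclohexadienone A6. The road is convergent and delivers ring A with O1 (silyl) and O3 (ethyl) differentiated and the side chain with both stereocentres already in place. On the O1/O3 question it is better than the chosen plan, which relies on lithium chelation at the ring-B closure. Against it, the C4 centre of A4 becomes planar in the vinylketene and is re-made in the electrocyclisation under the influence of remote side-chain centres only. C6 in A6 carries prenyl but no isobutyryl, so a hindered C-acylation with stereocontrol remains. A4 itself, with a quaternary carbon and a chiral substituent, is a long synthesis. The chosen plan offers cheap starting materials and a secured C4/C6 relation.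

**Alternative 3:** The cut is C1–C6. With KOC(CH3)3 the β-diketone carbon of the side arm of the dihydrofuran ester A7 would add to the ester carbon and close ring A as the enolised trione A8. Ring B and its attachment to O3 are settled before ring A exists, so the O1/O3 ambiguity of the chosen plan does not arise; the closure is a standard intramolecular Claisen condensation. The weak points are the precursor and the end. A7 needs the quaternary C4 built next to a dihydrofuran carbon with control relative to C2', which means a long linear sequence. A8 again has an enolic C6, so the route ends with the same uncontrolled quaternisation as Alternative 1. The chosen plan is weaker in the regiochemistry of ring B but makes both quaternary centres in one step with their relation enforced.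

Key step: step 5

Remark: the enantiomer of 1-phenylethylamine that gives the less soluble salt with the (1S,5R)-acid is used in step 6.
Remark: the enolisable triones 9, 12, 16 and 20 are written in one tautomeric form.

## Steps

Step 1
Reactants: 1 carvacrol; 2 allyl bromide
Product: 3 allyl carvacryl ether, 1-methyl-4-(propan-2-yl)-2-(prop-2-en-1-yloxy)benzene
Conditions: K2CO3, acetone, reflux
Reagents that add atoms: none
Why: Williamson ether synthesis; the phenoxide is alkylated at oxygen by the reactive allylic bromide under these standard conditions.

Step 2
Reactants: 3 allyl carvacryl ether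
Product: 4 6-allylcarvacrol, 6-methyl-3-(propan-2-yl)-2-(prop-2-en-1-yl)phenol
Conditions: PhNEt2, 200 °C
Reagents that add atoms: none
Why: Aromatic Claisen rearrangement; the [3,3] shift should go to the only free ortho position, between oxygen and the isopropyl-bearing carbon, and tautomerisation restores the phenol.

Step 3
Reactants: 4 6-allylcarvacrol
Product: 5 tert-butyl(dimethyl)[6-methyl-3-(propan-2-yl)-2-(prop-2-en-1-yl)phenoxy]silane
Conditions: TBSCl, imidazole, DMF, 40 °C
Reagents that add atoms: tert-butyldimethylsilyl chloride, CC(C)(C)[Si](C)(C)Cl
Why: Standard silylation of a 2,6-disubstituted phenol. The silyl ether is chosen because it survives dissolving-metal reduction and leaves from oxygen after the first acylation in step 5.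

Step 4
Reactants: 5 aryl silyl ether
Product: 6 racemic tert-butyl(dimethyl){[2-methyl-5-(propan-2-yl)-6-(prop-2-en-1-yl)cyclohexa-1,4-dien-1-yl]oxy}silane
Conditions: Li, NH3 (l), THF, t-BuOH, −78 → −33 °C; solid NH4Cl
Reagents that add atoms: none
Why: Birch reduction of an aryl silyl ether. Protonation at the unsubstituted carbon meta to oxygen and at the para-related allyl-bearing carbon keeps oxygen and two alkyl groups on the double bonds, whereas the other para pair would place two alkyl groups on sp3 carbons. The alcohol present from the start keeps amide low so the allyl group should not migrate; the new stereocentre is racemic and is erased in step 5.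

Step 5
Reactants: 6 silyl dienol ether; 7 malonyl dichloride
Product: 9 racemic (1RS,5SR)-1-methyl-5-(prop-2-en-1-yl)-6-(propan-2-yl)bicyclo[3.3.1]non-6-ene-2,4,9-trione, via keto acid chloride 8 (not isolated)
Conditions: 7 (2 equiv), Et2O, −20 °C; then KOH, BnEt3NCl (cat.), H2O, −20 °C → rt; aq. HCl
Reagents that add atoms: none
Why: The silyl enol ether carbon that bears the methyl group (future C4) is C-acylated by one acid chloride of 7 (or the derived chlorocarbonyl ketene), and chloride removes the silyl group from the oxocarbenium ion, so the neutral β,γ-unsaturated ketone 8 is formed and no dienol ether persists. Aqueous KOH with the phase-transfer salt then removes the proton at the allyl-bearing carbon (α to the ketone and allylic), and the extended potassium enolate is acylated at this α-carbon by the second acid chloride, which forms C1–C6 and closes ring A. The closest known reaction is the Effenberger annulation of cyclohexanone silyl or methyl enol ethers with malonyl dichloride to bicyclo[3.3.1]nonane-2,4,9-triones, run in its two-stage form with base. The ring closure is 6-(enolexo)-exo-trig. The configuration at C4 is set without control in the first acylation (hence a racemate), and C6 is controlled by C4 through the tether, because a three-atom chain on C4 can reach C6 only on its own face; both new centres are bridgeheads and only the cis-1,3 product can form. The step needs C- over O-acylation, attack at the α-carbon (C6) and not at the ring CH in the γ-position of the extended enolate, and reaction of the enol ether in preference to the two isolated alkenes. The last point is secured by the much higher nucleophilicity of the silyl enol ether; the α/γ point is the reason for a silyl and not an alkyl enol ether, since a metal dienolate is acylated at its α-carbon, the site of highest charge, whereas a persisting alkyl dienol ether would favour γ. The stereocentre of 6 is lost on enolisation, so its racemic nature has no consequence.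

Step 6
Reactants: 9 racemic bicyclic trione; 10 1-phenylethylamine
Product: 11 1-phenylethan-1-aminium salt of the enolate of the (1S,5R)-trione
Conditions: 10 (0.5 equiv, antipode chosen for crystallisation of 11), EtOAc, rt; recrystallisation from EtOAc–heptane to constant rotation
Reagents that add atoms: none
Why: Classical resolution through diastereomeric ammonium salts; the enolised trione is a vinylogous carboxylic acid and should form a stable salt. Its carbonyl groups, flanked by quaternary bridgeheads, are not expected to condense with the amine at room temperature.

Step 7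
Reactants: 11 resolved ammonium salt
Product: 13 (1R,5S)-4-methoxy-5-methyl-1-(prop-2-en-1-yl)-8-(propan-2-yl)bicyclo[3.3.1]nona-3,7-diene-2,9-dione, via free trione 12 (not isolated)
Conditions: 1 M HCl, EtOAc, 0 °C; then TMSCHN2, PhMe–MeOH, 0 °C → rt
Reagents that add atoms: trimethylsilyldiazomethane, C[Si](C)(C)C=[N+]=[N-]
Why: The acid wash frees the enol 12, which is O-methylated as a vinylogous acid. The oxygen next to the methyl bridgehead is the less hindered one and should be methylated mainly. The regioisomeric ether behaves in the same way in steps 8 to 10 and converges on 16, or is recycled with LiCl.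

Step 8
Reactants: 13 bicyclic methyl enol ether
Product: 14 (2R,6S)-5-methoxy-6-methyl-2-(2-methylpropanoyl)-2,6-bis(2-oxoethyl)cyclohex-4-ene-1,3-dione
Conditions: K2OsO4·2H2O (cat.), NaIO4, 2,6-lutidine, dioxane–H2O, rt
Reagents that add atoms: sodium periodate, [Na+].[O-]I(=O)(=O)=O; water, O
Why: Lemieux–Johnson cleavage of both isolated alkenes; the electron-poor vinylogous ester should not be osmylated. Cleavage of the ring alkene opens the bridge to the isobutyryl ketone on C6 and an acetaldehyde arm on C4, and the allyl group gives the second aldehyde; C4 and C6 are not touched.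

Step 9
Reactants: 14 keto-dialdehyde
Product: 15 (2R,6S)-5-methoxy-6-methyl-2,6-bis(3-methylbut-2-en-1-yl)-2-(2-methylpropanoyl)cyclohex-4-ene-1,3-dione
Conditions: i-PrPPh3I, n-BuLi, THF, 0 °C; then 14, −78 → 0 °C
Reagents that add atoms: isopropyltriphenylphosphonium iodide, CC(C)[P+](c1ccccc1)(c1ccccc1)c1ccccc1.[I-]
Why: Double Wittig olefination with the non-stabilised isopropylidene ylide, the usual way from a CH2CHO arm to a prenyl group. Aldehydes react far faster than the hindered ketones or the vinylogous ester, and low temperature with excess ylide should outrun enolisation and aldol reaction.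

Step 10
Reactants: 15 diprenyl methyl enol ether
Product: 16 (2R,6S)-5-hydroxy-6-methyl-2,6-bis(3-methylbut-2-en-1-yl)-2-(2-methylpropanoyl)cyclohex-4-ene-1,3-dione
Conditions: LiCl, DMSO, 120 °C; aq. NaH2PO4
Reagents that add atoms: none
Why: Nucleophilic demethylation of a vinylogous methyl ester by chloride (SN2 at the methyl group). The neutral conditions avoid acid, which would cyclise an enol onto a prenyl group, and hydroxide, which would cleave an acyl group from C6.

Step 11
Reactants: 17 nerol
Product: 18 [(2R,3S)-3-methyl-3-(4-methylpent-3-en-1-yl)oxiran-2-yl]methanol
Conditions: Ti(OiPr)4 (cat.), D-(−)-diethyl tartrate, t-BuOOH, 4 Å MS, CH2Cl2, −20 °C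
Reagents that add atoms: tert-butyl hydroperoxide, CC(C)(C)OO
Why: Sharpless asymmetric epoxidation; the catalyst formed from Ti(OiPr)4 and the tartrate delivers oxygen only to the allylic alcohol alkene, and the D-(−)-tartrate gives the (2R,3S) epoxide from the Z-alcohol. This sets C3' and the centre that becomes C2' after inversion.

Step 12
Reactants: 18 epoxy alcohol
Product: 19 (2S,3S)-3-(iodomethyl)-2-methyl-2-(4-methylpent-3-en-1-yl)oxirane
Conditions: PPh3, I2, imidazole, Et2O–MeCN, 0 °C, dark
Reagents that add atoms: iodine, II
Why: Appel-type conversion of a primary alcohol into the iodide under neutral conditions that leave the epoxide intact. No stereocentre is touched; the descriptor at the CH carbon changes only through the priority of CH2I.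

Step 13
Reactants: 16 enolised trione; 19 epoxy iodide
Product: 21 (2S,5R,7S)-2-[(2S)-2-hydroxy-6-methylhept-5-en-2-yl]-7-methyl-5,7-bis(3-methylbut-2-en-1-yl)-5-(2-methylpropanoyl)-2,3-dihydro-1-benzofuran-4,6(5H,7H)-dione, via epoxy trione 20 (not isolated)
Conditions: LiOt-Bu (2.2 equiv), THF–PhMe, 0 → 50 °C; aq. NH4Cl
Reagents that add atoms: none
Why: C-alkylation of the lithium enolate at C2 by the soft primary iodide, then 5-exo-tet opening of the epoxide at C2' by the enolate oxygen; this follows the one-pot formation of 2-(hydroxyalkyl)dihydrofurans from cyclic 1,3-diones and halomethyl epoxides. C2' is inverted to (S) and C3' keeps its configuration as the tertiary alcohol. Lithium held between O1 and the isobutyryl oxygen should leave O3 as the free nucleophile, and the bulky alkoxide base does not attack the acyl groups on C6.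

## Compound list

1 | carvacrol, 2-methyl-5-(propan-2-yl)phenol | CC(C)c1ccc(C)c(O)c1 | starting material
2 | allyl bromide, 3-bromoprop-1-ene | C=CCBr | starting material
3 | 1-methyl-4-(propan-2-yl)-2-(prop-2-en-1-yloxy)benzene | Cc1ccc(C(C)C)cc1OCC=C | intermediate
4 | 6-methyl-3-(propan-2-yl)-2-(prop-2-en-1-yl)phenol (6-allylcarvacrol) | Cc1ccc(C(C)C)c(CC=C)c1O | intermediate
5 | tert-butyl(dimethyl)[6-methyl-3-(propan-2-yl)-2-(prop-2-en-1-yl)phenoxy]silane | Cc1ccc(C(C)C)c(CC=C)c1O[Si](C)(C)C(C)(C)C | intermediate
6 | racemic tert-butyl(dimethyl){[2-methyl-5-(propan-2-yl)-6-(prop-2-en-1-yl)cyclohexa-1,4-dien-1-yl]oxy}silane | CC(C)(C)[Si](C)(C)OC1=C(C)CC=C(C(C)C)C1CC=C | intermediate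
7 | malonyl dichloride, propanedioyl dichloride | O=C(Cl)CC(Cl)=O | starting material
8 | 3-[1-methyl-2-oxo-4-(propan-2-yl)-3-(prop-2-en-1-yl)cyclohex-4-en-1-yl]-3-oxopropanoyl chloride (racemic, both epimers at the allyl-bearing carbon) | O=C(Cl)CC(=O)C1(C)CC=C(C(C)C)C(CC=C)C1=O | intermediate (not isolated)
9 | racemic (1RS,5SR)-1-methyl-5-(prop-2-en-1-yl)-6-(propan-2-yl)bicyclo[3.3.1]non-6-ene-2,4,9-trione | CC(C)C1=CCC2(C)C(=O)CC(=O)C1(CC=C)C2=O | intermediate
10 | 1-phenylethan-1-amine (one enantiomer; amine stereocentre left unspecified in the SMILES of 10 and 11) | CC(N)c1ccccc1 | starting material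
11 | 1-phenylethan-1-aminium salt of the enolate of (1S,5R)-1-methyl-5-(prop-2-en-1-yl)-6-(propan-2-yl)bicyclo[3.3.1]non-6-ene-2,4,9-trione | CC([NH3+])c1ccccc1.CC(C)C1=CC[C@@]2(C)C(=O)C=C([O-])[C@]1(CC=C)C2=O | intermediate
12 | (1S,5R)-1-methyl-5-(prop-2-en-1-yl)-6-(propan-2-yl)bicyclo[3.3.1]non-6-ene-2,4,9-trione | CC(C)C1=CC[C@@]2(C)C(=O)CC(=O)[C@]1(CC=C)C2=O | intermediate (not isolated)
13 | (1R,5S)-4-methoxy-5-methyl-1-(prop-2-en-1-yl)-8-(propan-2-yl)bicyclo[3.3.1]nona-3,7-diene-2,9-dione | CC(C)C1=CC[C@@]2(C)C(OC)=CC(=O)[C@]1(CC=C)C2=O | intermediate
14 | (2R,6S)-5-methoxy-6-methyl-2-(2-methylpropanoyl)-2,6-bis(2-oxoethyl)cyclohex-4-ene-1,3-dione | COC1=CC(=O)[C@@](CC=O)(C(=O)C(C)C)C(=O)[C@@]1(C)CC=O | intermediate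
15 | (2R,6S)-5-methoxy-6-methyl-2,6-bis(3-methylbut-2-en-1-yl)-2-(2-methylpropanoyl)cyclohex-4-ene-1,3-dione | COC1=CC(=O)[C@@](CC=C(C)C)(C(=O)C(C)C)C(=O)[C@@]1(C)CC=C(C)C | intermediate
16 | (2R,6S)-5-hydroxy-6-methyl-2,6-bis(3-methylbut-2-en-1-yl)-2-(2-methylpropanoyl)cyclohex-4-ene-1,3-dione | OC1=CC(=O)[C@@](CC=C(C)C)(C(=O)C(C)C)C(=O)[C@@]1(C)CC=C(C)C | intermediate
17 | nerol, (2Z)-3,7-dimethylocta-2,6-dien-1-ol | CC(C)=CCC/C(C)=C\CO | starting material
18 | [(2R,3S)-3-methyl-3-(4-methylpent-3-en-1-yl)oxiran-2-yl]methanol | CC(C)=CCC[C@]1(C)O[C@@H]1CO | intermediate
19 | (2S,3S)-3-(iodomethyl)-2-methyl-2-(4-methylpent-3-en-1-yl)oxirane | CC(C)=CCC[C@]1(C)O[C@@H]1CI | intermediate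
20 | (2R,6S)-5-hydroxy-6-methyl-4-{[(2R,3S)-3-methyl-3-(4-methylpent-3-en-1-yl)oxiran-2-yl]methyl}-2,6-bis(3-methylbut-2-en-1-yl)-2-(2-methylpropanoyl)cyclohex-4-ene-1,3-dione | OC1=C(C[C@H]2O[C@@]2(C)CCC=C(C)C)C(=O)[C@@](CC=C(C)C)(C(=O)C(C)C)C(=O)[C@@]1(C)CC=C(C)C | intermediate (not isolated)
21 | (2S,5R,7S)-2-[(2S)-2-hydroxy-6-methylhept-5-en-2-yl]-7-methyl-5,7-bis(3-methylbut-2-en-1-yl)-5-(2-methylpropanoyl)-2,3-dihydro-1-benzofuran-4,6(5H,7H)-dione | CC(C)=CCC[C@](C)(O)[C@@H]1CC2=C(O1)[C@](C)(CC=C(C)C)C(=O)[C@](CC=C(C)C)(C(=O)C(C)C)C2=O | target

## Step count and uncertain steps

Total step count: 13. Longest linear sequence: 11 steps (steps 1 to 10 and step 13, from carvacrol).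

**Step 5 (key step).** The second acylation may be misdirected. The enolate may be acylated at oxygen to an enol lactone, or the ring CH in the γ-position may attack instead of C6. C6 is fully substituted and flanked by the isopropyl-bearing carbon, and an extended enol derivative has its largest frontier coefficient at γ. Base may also move the ring alkene into conjugation before closure. The fallback sets out from 6 and makes the two bonds one at a time. The first-stage acylation is run with methyl 3-chloro-3-oxopropanoate in place of 7 and gives the β-keto ester methyl 3-[1-methyl-2-oxo-4-(propan-2-yl)-3-(prop-2-en-1-yl)cyclohex-4-en-1-yl]-3-oxopropanoate F1. Its side-chain ketone is O-methylated (HC(OMe)3, MeOH, cat. H2SO4) to the β-methoxy acrylate F2. LiN(iPr)2 in THF at −78 °C then removes the only ring α-proton, and the lithium dienolate adds to the ester at its α-carbon in an intramolecular Claisen condensation. Methoxide released in the condensation can interconvert the acrylate isomers by addition–elimination, so both should pass through the one that can close. The product is the racemic methyl ether F3, with the methoxy group already on the carbon next to the methyl bridgehead. Its enantiomers are separated by preparative chromatography on a chiral stationary phase, and the route is rejoined at 13.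

**Step 13.** The ambident enolate may be alkylated at oxygen in the intermolecular stage, and the ring may close through O1 instead of O3, since both enolate oxygens can reach C2' in a 5-exo mode; the preference for O3 rests only on lithium chelation and on the smaller substituents at C4. The fallback sets out from 18 and 16 and makes the C2–C1' bond by condensation and reduction instead of substitution. 18 is oxidised (Dess–Martin periodinane, NaHCO3) to the epoxy aldehyde (2S,3S)-3-methyl-3-(4-methylpent-3-en-1-yl)oxirane-2-carbaldehyde F4. F4 is combined with 16, L-proline (cat.) and the Hantzsch ester in CH2Cl2 in a three-component reductive alkylation, the reliable C-alkylation of 2-unsubstituted cyclic triones. This gives 20 as an isolated compound, where the route is rejoined; 20 is then closed with LiOt-Bu as in step 13.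

**Step 4.** The silyl group may be lost to amide or alkoxide, or the allyl double bond may migrate into conjugation with the arene and then be reduced. The fallback sets out from 4 and uses a methyl ether. 4 is methylated (MeI, K2CO3, acetone) to 2-methoxy-1-methyl-4-(propan-2-yl)-3-(prop-2-en-1-yl)benzene F5, which is reduced under the same Birch conditions to the methyl dienol ether F6. F6 is annulated with 7 (Et2O, −20 °C; KOH, BnEt3NCl), with chloride removing the methyl group at the end, and the route is rejoined at 9. The price is that the dienol ether persists after the first acylation, so the γ-closure of step 5 becomes more likely.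

**Step 6.** Neither diastereomeric salt may crystallise selectively (oiling out or a solid solution). The fallback sets out from 9 and separates covalent diastereomers instead of salts.
- 9 is O-acylated with (1S,4R)-camphanoyl chloride (Et3N, CH2Cl2, −20 °C, without a nucleophilic acyl-transfer catalyst, which would promote O-to-C acyl migration). The oxygen next to the methyl bridgehead is the less hindered one and should be acylated mainly.
- The diastereomeric enol esters are separated by crystallisation or chromatography on silica. The one derived from the (1S,5R)-trione is (1R,5S)-5-methyl-2,9-dioxo-1-(prop-2-en-1-yl)-8-(propan-2-yl)bicyclo[3.3.1]nona-3,7-dien-4-yl (1S,4R)-4,7,7-trimethyl-3-oxo-2-oxabicyclo[2.2.1]heptane-1-carboxylate F7.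
- F7 is cleaved with LiOH in THF–H2O at 0 °C; the trione survives aqueous hydroxide as its enolate, as it does in step 5. Acidification gives 12, where the route is rejoined before the methylation of step 7.

**Step 8.** Osmylation of the hindered trisubstituted ring alkene may stop short, so that only the allyl group is cleaved and the bridge stays closed. The fallback sets out from 13 and uses ozonolysis (O3, CH2Cl2–MeOH, −78 °C, stopped at the first persistent colour of ozone; then Me2S). A 1,3-dipolar cycloaddition is much less sensitive to steric shielding than osmate ester formation. It gives 14 directly and makes no new compound.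

## Further compounds

F1 | step 5 | methyl 3-[1-methyl-2-oxo-4-(propan-2-yl)-3-(prop-2-en-1-yl)cyclohex-4-en-1-yl]-3-oxopropanoate (racemic) | COC(=O)CC(=O)C1(C)CC=C(C(C)C)C(CC=C)C1=O
F2 | step 5 | methyl (2E)-3-methoxy-3-[1-methyl-2-oxo-4-(propan-2-yl)-3-(prop-2-en-1-yl)cyclohex-4-en-1-yl]prop-2-enoate (racemic) | CO/C(=C/C(=O)OC)C1(C)CC=C(C(C)C)C(CC=C)C1=O
F3 | step 5 | racemic 4-methoxy-5-methyl-1-(prop-2-en-1-yl)-8-(propan-2-yl)bicyclo[3.3.1]nona-3,7-diene-2,9-dione | CC(C)C1=CCC2(C)C(OC)=CC(=O)C1(CC=C)C2=O
F4 | step 13 | (2S,3S)-3-methyl-3-(4-methylpent-3-en-1-yl)oxirane-2-carbaldehyde | CC(C)=CCC[C@]1(C)O[C@@H]1C=O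
F5 | step 4 | 2-methoxy-1-methyl-4-(propan-2-yl)-3-(prop-2-en-1-yl)benzene | COc1c(C)ccc(C(C)C)c1CC=C
F6 | step 4 | racemic 1-methoxy-2-methyl-5-(propan-2-yl)-6-(prop-2-en-1-yl)cyclohexa-1,4-diene | COC1=C(C)CC=C(C(C)C)C1CC=C
F7 | step 6 | (1R,5S)-5-methyl-2,9-dioxo-1-(prop-2-en-1-yl)-8-(propan-2-yl)bicyclo[3.3.1]nona-3,7-dien-4-yl (1S,4R)-4,7,7-trimethyl-3-oxo-2-oxabicyclo[2.2.1]heptane-1-carboxylate | CC(C)C1=CC[C@@]2(C)C(OC(=O)[C@@]34CC[C@@](C)(C(=O)O3)C4(C)C)=CC(=O)[C@]1(CC=C)C2=O
F0 | step 8 | none | none
A1 | alternative 1 | 4-methyl-4-(3-methylbut-2-en-1-yl)-6-(2-methylpropanoyl)cyclohexane-1,3,5-trione, enol form, C4 as in 21 | CC(C)C(=O)C1=C(O)CC(=O)[C@](C)(CC=C(C)C)C1=O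
A2 | alternative 1 | (2S)-6-methyl-2-[(2S)-oxiran-2-yl]hept-5-en-2-ol | CC(C)=CCC[C@](C)(O)[C@@H]1CO1
A3 | alternative 1 | ring A/B enol with C4, C2' and C3' set and C6 enolic | CC(C)=CCC[C@](C)(O)[C@@H]1CC2=C(O1)[C@](C)(CC=C(C)C)C(=O)C(C(=O)C(C)C)=C2O
A4 | alternative 2 | 3-ethoxy-4-methyl-4-(3-methylbut-2-en-1-yl)cyclobut-2-enone carrying the bis(triethylsilyl)-protected side chain on C2 | CCOC1=C(C[C@H](O[Si](CC)(CC)CC)[C@@](C)(O[Si](CC)(CC)CC)CCC=C(C)C)C(=O)C1(C)CC=C(C)C
A5 | alternative 2 | 1-(triisopropylsiloxy)-5-methylhex-4-en-1-yne | CC(C)=CCC#CO[Si](C(C)C)(C(C)C)C(C)C
A6 | alternative 2 | ring A cyclohexa-2,4-dienone with C1 silyl enol ether and C3 ethyl enol ether | CCOC1=C(C[C@H](O[Si](CC)(CC)CC)[C@@](C)(O[Si](CC)(CC)CC)CCC=C(C)C)C(O[Si](C(C)C)(C(C)C)C(C)C)=C(CC=C(C)C)C(=O)[C@@]1(C)CC=C(C)C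
A7 | alternative 3 | methyl 4,5-dihydrofuran-3-carboxylate carrying the β-diketone side arm on C2 and the triethylsilyl-protected carbinol on C5 | CC(C)=CCC[C@](C)(O[Si](CC)(CC)CC)[C@@H]1CC(C(=O)OC)=C(O1)[C@](C)(CC=C(C)C)C(=O)CC(=O)C(C)C
A8 | alternative 3 | ring A/B enol, triethylsilyl ether at C3', C6 enolic | CC(C)=CCC[C@](C)(O[Si](CC)(CC)CC)[C@@H]1CC2=C(O1)[C@](C)(CC=C(C)C)C(=O)C(C(=O)C(C)C)=C2O
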